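**Retrosynthetic overview**

- Feature: the 2,2-dimethyl-2H-pyran ring is fused to the benzene ring through O1–C8a and C4–C4a; its carbons C2 (with both methyls), C3 and C4 can all be delivered as one 1,1-dimethylpropargyl group on the C8a oxygen.
- Target 20 ⇐ bis-TBS chromene 19 (desilylation) ⇐ aryl 1,1-dimethylpropargyl ether 15 (propargyl Claisen shift, 1,5-H shift, oxa-6π closure; C4–C4a first, then O1–C2).
- 15 ⇐ phenol 13 + 3-chloro-3-methylbut-1-yne 14; 13 ⇐ aryl ketone 12 ⇐ aryllithium from benzyl ether 9 + S Weinreb amide 7.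
- 7 ⇐ L-tyrosine 1; diazotisation with net retention sets the only stereocentre (S).
- Ring order: both benzene rings are bought; the pyran ring is the only ring made, in step 8, after all organometallic chemistry.

Key step: step 8

**Route**

Step 1
Reactants: 1 L-tyrosine
Product: 4 (S)-2-hydroxy-3-(4-hydroxyphenyl)propanoic acid, via diazonium carboxylate 2 (not isolated), via alpha-lactone 3 (not isolated)
Conditions: NaNO2, 1 M H2SO4 aq, 0 °C to rt
Reagents that add atoms: water, O
Why: Diazotisation of the α-amino acid (van Slyke-type deamination): the carboxylate expels N2 with inversion to α-lactone 3 and water reopens it with a second inversion, so the S centre of L-tyrosine is carried over with net retention; slow nitrite addition in cold dilute acid limits nitrosation of the phenol ring.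

Step 2
Reactants: 4 (S)-2-hydroxy-3-(4-hydroxyphenyl)propanoic acid
Product: 6 (S)-2-hydroxy-3-(4-hydroxyphenyl)-N-methoxy-N-methylpropanamide, via benzotriazolyl ester 5 (not isolated)
Conditions: MeNHOMe·HCl, EDC·HCl, HOBt, N-methylmorpholine, CH2Cl2/DMF, 0 °C to rt
Reagents that add atoms: N,O-dimethylhydroxylamine hydrochloride, CNOC.Cl
Why: Carbodiimide amide coupling through the HOBt active ester gives the Weinreb amide; the amine outcompetes the phenol and the secondary hydroxyl, and an α-hydroxy acid has no oxazolone pathway for racemisation.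

Step 3
Reactants: 6 (S)-2-hydroxy-3-(4-hydroxyphenyl)-N-methoxy-N-methylpropanamide
Product: 7 (S)-2-(tert-butyldimethylsilyloxy)-3-[4-(tert-butyldimethylsilyloxy)phenyl]-N-methoxy-N-methylpropanamide
Conditions: TBSCl (2.5 equiv), imidazole, DMF, rt
Reagents that add atoms: tert-butyldimethylsilyl chloride (TBSCl), CC(C)(C)[Si](C)(C)Cl
Why: Imidazole-promoted silylation (Corey conditions) should protect the phenol and the secondary alcohol as TBS ethers in one operation and leave the Weinreb amide untouched.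

Step 4
Reactants: 8 4-bromo-3-methoxyphenol
Product: 9 4-(benzyloxy)-1-bromo-2-methoxybenzene
Conditions: BnBr, K2CO3, DMF, rt
Reagents that add atoms: benzyl bromide, BrCc1ccccc1
Why: Williamson ether synthesis; the benzyl ether withstands the organolithium step and can later be removed by neutral hydrogenolysis without touching silyl ethers.

Step 5
Reactants: 9 4-(benzyloxy)-1-bromo-2-methoxybenzene; 7 (S)-2-(tert-butyldimethylsilyloxy)-3-[4-(tert-butyldimethylsilyloxy)phenyl]-N-methoxy-N-methylpropanamide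
Product: 12 (S)-1-[4-(benzyloxy)-2-methoxyphenyl]-2-(tert-butyldimethylsilyloxy)-3-[4-(tert-butyldimethylsilyloxy)phenyl]propan-1-one, via aryllithium 10 (not isolated), via tetrahedral lithium chelate 11 (not isolated)
Conditions: n-BuLi, THF, −78 °C; then 7, −78 °C; aq NH4Cl
Reagents that add atoms: none
Why: Bromine–lithium exchange places lithium regiospecifically on the carbon ortho to OMe, and the Weinreb ketone synthesis stops at the N-methoxy chelate 11, so over-addition is excluded and the α-silyloxy centre, not enolised at −78 °C, should stay S.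

Step 6
Reactants: 12 (S)-1-[4-(benzyloxy)-2-methoxyphenyl]-2-(tert-butyldimethylsilyloxy)-3-[4-(tert-butyldimethylsilyloxy)phenyl]propan-1-one
Product: 13 (S)-2-(tert-butyldimethylsilyloxy)-3-[4-(tert-butyldimethylsilyloxy)phenyl]-1-(4-hydroxy-2-methoxyphenyl)propan-1-one
Conditions: H2 (1 atm), 10% Pd/C, EtOAc, rt
Reagents that add atoms: none
Why: Hydrogenolysis of an aryl benzyl ether over Pd/C is fast and neutral; in ethyl acetate at 1 atm the electron-rich, hindered aryl ketone and both silyl ethers should survive if the reaction is stopped at full debenzylation.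

Step 7
Reactants: 13 (S)-2-(tert-butyldimethylsilyloxy)-3-[4-(tert-butyldimethylsilyloxy)phenyl]-1-(4-hydroxy-2-methoxyphenyl)propan-1-one; 14 3-chloro-3-methylbut-1-yne
Product: 15 (S)-2-(tert-butyldimethylsilyloxy)-3-[4-(tert-butyldimethylsilyloxy)phenyl]-1-{2-methoxy-4-[(2-methylbut-3-yn-2-yl)oxy]phenyl}propan-1-one
Conditions: CuCl2·2H2O (cat.), DBU (1.1 equiv), dry MeCN, 0 °C
Reagents that add atoms: none
Why: Copper-catalysed O-propargylation of a phenol with a tertiary propargylic chloride (Godfrey-type etherification), which suits acidic para-acyl phenols; with DBU near one equivalent at 0 °C the phenoxide rather than free amidine is the base present, so the α-silyloxy ketone should not be enolised.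

Step 8
Reactants: 15 (S)-2-(tert-butyldimethylsilyloxy)-3-[4-(tert-butyldimethylsilyloxy)phenyl]-1-{2-methoxy-4-[(2-methylbut-3-yn-2-yl)oxy]phenyl}propan-1-one
Product: 19 (S)-2-(tert-butyldimethylsilyloxy)-3-[4-(tert-butyldimethylsilyloxy)phenyl]-1-(7-methoxy-2,2-dimethyl-2H-chromen-6-yl)propan-1-one, via allenyl dienone 16 (not isolated), via ortho-allenylphenol 17 (not isolated), via ortho-quinone methide 18 (not isolated)
Conditions: o-xylene (degassed), 145 °C, Ar
Reagents that add atoms: none
Why: Heating triggers an aryl propargyl Claisen ([3,3]) shift that bonds the alkyne terminus to the ring carbon para to OMe (the future C4a), forming C4–C4a in allenyl dienone 16, which tautomerises to ortho-allenylphenol 17; a 1,5-hydrogen shift from the phenol OH to the central allene carbon then gives the Z ortho-quinone methide 18. The pyran ring is closed by a thermal disrotatory oxa-6π electrocyclisation of 18 that forms O1–C2 and restores the aromatic ring. The closest known reaction is the thermal conversion of aryl 1,1-dimethylpropargyl ethers, para-acyl ones included, into 2,2-dimethyl-2H-chromenes. No stereocentre is created (C2 carries two methyls) and the S α-silyloxy ketone is a spectator, since the medium is neutral and free of acid, base, metal or oxidant. The step needs regioselectivity between the two carbons ortho to the ether oxygen: the carbon between the two oxygens is flanked on both sides, whereas the carbon para to OMe has a free neighbour and is electronically favoured, and because the ortho oxygen is a methyl ether there is no ketone–phenol hydrogen bond to fix the ring double bonds toward the crowded carbon. The gem-dimethyl group accelerates the [3,3] step, so a hydrocarbon solvent at about 145 °C should suffice.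

Step 9
Reactants: 19 (S)-2-(tert-butyldimethylsilyloxy)-3-[4-(tert-butyldimethylsilyloxy)phenyl]-1-(7-methoxy-2,2-dimethyl-2H-chromen-6-yl)propan-1-one
Product: 20 Lespeflorin C7, (S)-2-hydroxy-3-(4-hydroxyphenyl)-1-(7-methoxy-2,2-dimethyl-2H-chromen-6-yl)propan-1-one
Conditions: TBAF, AcOH (1:1), THF, 0 °C to rt
Reagents that add atoms: none
Why: Fluoride-induced Si–O cleavage removes the aryl and the α-keto secondary TBS ethers; acetic acid buffering keeps the medium near neutral, so the liberated acyloin should neither epimerise nor undergo α-ketol transposition, and the chromene is not exposed to strong acid.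

**Compound list**

1 | L-tyrosine | N[C@@H](Cc1ccc(O)cc1)C(=O)O | starting material
2 | (S)-1-carboxylato-2-(4-hydroxyphenyl)ethanediazonium (diazonium carboxylate) | N#[N+][C@@H](Cc1ccc(O)cc1)C(=O)[O-] | intermediate
3 | (R)-3-[(4-hydroxyphenyl)methyl]oxiran-2-one (α-lactone) | O1[C@H](Cc2ccc(O)cc2)C1=O | intermediate
4 | (S)-2-hydroxy-3-(4-hydroxyphenyl)propanoic acid | O[C@@H](Cc1ccc(O)cc1)C(=O)O | intermediate
5 | 1H-benzotriazol-1-yl (S)-2-hydroxy-3-(4-hydroxyphenyl)propanoate | O=C(On1nnc2ccccc12)[C@@H](O)Cc1ccc(O)cc1 | intermediate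
6 | (S)-2-hydroxy-3-(4-hydroxyphenyl)-N-methoxy-N-methylpropanamide | CON(C)C(=O)[C@@H](O)Cc1ccc(O)cc1 | intermediate
7 | (S)-2-(tert-butyldimethylsilyloxy)-3-[4-(tert-butyldimethylsilyloxy)phenyl]-N-methoxy-N-methylpropanamide | CON(C)C(=O)[C@@H](O[Si](C)(C)C(C)(C)C)Cc1ccc(O[Si](C)(C)C(C)(C)C)cc1 | intermediate
8 | 4-bromo-3-methoxyphenol | COc1cc(O)ccc1Br | starting material
9 | 4-(benzyloxy)-1-bromo-2-methoxybenzene | COc1cc(OCc2ccccc2)ccc1Br | intermediate
10 | [4-(benzyloxy)-2-methoxyphenyl]lithium | [Li]c1ccc(OCc2ccccc2)cc1OC | intermediate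
11 | lithium alkoxide of the N-methoxy-N-methyl hemiaminal from 10 and 7 (S at the silyloxy carbon, hemiaminal carbon unassigned) | COc1cc(OCc2ccccc2)ccc1C(O[Li])(N(C)OC)[C@@H](O[Si](C)(C)C(C)(C)C)Cc1ccc(O[Si](C)(C)C(C)(C)C)cc1 | intermediate
12 | (S)-1-[4-(benzyloxy)-2-methoxyphenyl]-2-(tert-butyldimethylsilyloxy)-3-[4-(tert-butyldimethylsilyloxy)phenyl]propan-1-one | COc1cc(OCc2ccccc2)ccc1C(=O)[C@@H](O[Si](C)(C)C(C)(C)C)Cc1ccc(O[Si](C)(C)C(C)(C)C)cc1 | intermediate
13 | (S)-2-(tert-butyldimethylsilyloxy)-3-[4-(tert-butyldimethylsilyloxy)phenyl]-1-(4-hydroxy-2-methoxyphenyl)propan-1-one | COc1cc(O)ccc1C(=O)[C@@H](O[Si](C)(C)C(C)(C)C)Cc1ccc(O[Si](C)(C)C(C)(C)C)cc1 | intermediate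
14 | 3-chloro-3-methylbut-1-yne | CC(C)(Cl)C#C | starting material
15 | (S)-2-(tert-butyldimethylsilyloxy)-3-[4-(tert-butyldimethylsilyloxy)phenyl]-1-{2-methoxy-4-[(2-methylbut-3-yn-2-yl)oxy]phenyl}propan-1-one | C#CC(C)(C)Oc1ccc(C(=O)[C@@H](O[Si](C)(C)C(C)(C)C)Cc2ccc(O[Si](C)(C)C(C)(C)C)cc2)c(OC)c1 | intermediate
16 | 6-(3-methylbuta-1,2-dien-1-yl)cyclohexa-2,4-dien-1-one bearing 3-OMe and the 4-acyl side chain (S side chain, ring sp3 carbon unassigned) | O=C1C=C(OC)C(C(=O)[C@@H](O[Si](C)(C)C(C)(C)C)Cc2ccc(O[Si](C)(C)C(C)(C)C)cc2)=CC1C=C=C(C)C | intermediate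
17 | (S)-2-(tert-butyldimethylsilyloxy)-3-[4-(tert-butyldimethylsilyloxy)phenyl]-1-[4-hydroxy-2-methoxy-5-(3-methylbuta-1,2-dien-1-yl)phenyl]propan-1-one | Oc1cc(OC)c(C(=O)[C@@H](O[Si](C)(C)C(C)(C)C)Cc2ccc(O[Si](C)(C)C(C)(C)C)cc2)cc1C=C=C(C)C | intermediate
18 | (Z)-6-(3-methylbut-2-en-1-ylidene)cyclohexa-2,4-dien-1-one bearing 3-OMe and the 4-acyl side chain (ortho-quinone methide, S side chain) | O=C1C=C(OC)C(C(=O)[C@@H](O[Si](C)(C)C(C)(C)C)Cc2ccc(O[Si](C)(C)C(C)(C)C)cc2)=C/C1=C/C=C(C)C | intermediate
19 | (S)-2-(tert-butyldimethylsilyloxy)-3-[4-(tert-butyldimethylsilyloxy)phenyl]-1-(7-methoxy-2,2-dimethyl-2H-chromen-6-yl)propan-1-one | COc1cc2c(cc1C(=O)[C@@H](O[Si](C)(C)C(C)(C)C)Cc1ccc(O[Si](C)(C)C(C)(C)C)cc1)C=CC(C)(C)O2 | intermediate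
20 | Lespeflorin C7, (S)-2-hydroxy-3-(4-hydroxyphenyl)-1-(7-methoxy-2,2-dimethyl-2H-chromen-6-yl)propan-1-one | COc1cc2c(cc1C(=O)[C@@H](O)Cc1ccc(O)cc1)C=CC(C)(C)O2 | target

**Step count**

Total: 9 steps. Longest linear sequence: 8 steps (L-tyrosine 1 to 20 through steps 1, 2, 3, 5, 6, 7, 8, 9). The aryl branch (step 4) joins at step 5.

**Steps most likely to fail**

Step 8. The propargyl terminus may migrate in part to the carbon between the two oxygens and give the angular chromene, or the cascade may stall at the temperature the silyloxy ketone tolerates. The fallback sets out from phenol 13 and comes back at 19, replacing the sigmatropic C–C bond formation by a boron-templated ortho-alkylation. Phenol 13 would be heated with 3-methylbut-2-enal and PhB(OH)2 (propionic acid cat., toluene, reflux, water removal). Electrophilic attack para to OMe should give the (S)-configured 6-acyl-7-methoxy-4-(2-methylprop-1-en-1-yl)-2-phenyl-4H-1,3,2-benzodioxaborin F1, which fragments on heating to the same ortho-quinone methide 18 and closes to 19.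

Step 7. DBU may epimerise the α-silyloxy ketone or cleave the aryl silyl ether, and elimination of the tertiary chloride may outrun O-alkylation. The fallback sets out from 8 (with 14 and 7) and comes back at 19; etherification and the thermal cascade are run before any stereocentre or silyl ether is present. Phenol 8 and 14 under the same CuCl2·2H2O/DBU conditions should give 1-bromo-2-methoxy-4-[(2-methylbut-3-yn-2-yl)oxy]benzene F2. Heating F2 in o-xylene should pass through the bromo allenyl dienone F3, the bromo ortho-allenylphenol F4 and the bromo ortho-quinone methide F5 to 6-bromo-7-methoxy-2,2-dimethyl-2H-chromene F6, from which any angular isomer can be separated at this cheap stage. Bromine–lithium exchange (n-BuLi, THF, −78 °C) would give (7-methoxy-2,2-dimethyl-2H-chromen-6-yl)lithium F7. Addition of F7 to Weinreb amide 7 gives the tetrahedral lithium chelate F8, which releases 19 on aqueous NH4Cl quench.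

Step 9. Fluoride basicity may epimerise the freed acyloin or transpose it (α-ketol shift), and the hindered secondary silyl ether may come off slowly, while acidic alternatives endanger the chromene. The fallback sets out from 15 and comes back at 20; the order is reversed so that the neutral thermal cascade is the last step. Ether 15 would be desilylated with aqueous HF in MeCN, which is tolerable because no chromene is present yet, to give (S)-2-hydroxy-3-(4-hydroxyphenyl)-1-{2-methoxy-4-[(2-methylbut-3-yn-2-yl)oxy]phenyl}propan-1-one F9. Heating F9 in o-xylene or o-dichlorobenzene should pass through the free-hydroxyl allenyl dienone F10, ortho-allenylphenol F11 and ortho-quinone methide F12 directly to 20.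

**Further compounds**

F1 | step 8 | (S)-2-(tert-butyldimethylsilyloxy)-3-[4-(tert-butyldimethylsilyloxy)phenyl]-1-[7-methoxy-4-(2-methylprop-1-en-1-yl)-2-phenyl-4H-1,3,2-benzodioxaborin-6-yl]propan-1-one (C4 unassigned) | COc1cc2OB(c3ccccc3)OC(C=C(C)C)c2cc1C(=O)[C@@H](O[Si](C)(C)C(C)(C)C)Cc1ccc(O[Si](C)(C)C(C)(C)C)cc1
F2 | step 7 | 1-bromo-2-methoxy-4-[(2-methylbut-3-yn-2-yl)oxy]benzene | COc1cc(OC(C)(C)C#C)ccc1Br
F3 | step 7 | 4-bromo-3-methoxy-6-(3-methylbuta-1,2-dien-1-yl)cyclohexa-2,4-dien-1-one | O=C1C=C(OC)C(Br)=CC1C=C=C(C)C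
F4 | step 7 | 4-bromo-5-methoxy-2-(3-methylbuta-1,2-dien-1-yl)phenol | Oc1cc(OC)c(Br)cc1C=C=C(C)C
F5 | step 7 | (Z)-4-bromo-3-methoxy-6-(3-methylbut-2-en-1-ylidene)cyclohexa-2,4-dien-1-one | O=C1C=C(OC)C(Br)=C/C1=C/C=C(C)C
F6 | step 7 | 6-bromo-7-methoxy-2,2-dimethyl-2H-chromene | COc1cc2OC(C)(C)C=Cc2cc1Br
F7 | step 7 | (7-methoxy-2,2-dimethyl-2H-chromen-6-yl)lithium | COc1cc2OC(C)(C)C=Cc2cc1[Li]
F8 | step 7 | lithium alkoxide of the N-methoxy-N-methyl hemiaminal from F7 and 7 (S at the silyloxy carbon, hemiaminal carbon unassigned) | COc1cc2OC(C)(C)C=Cc2cc1C(O[Li])(N(C)OC)[C@@H](O[Si](C)(C)C(C)(C)C)Cc1ccc(O[Si](C)(C)C(C)(C)C)cc1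
F9 | step 9 | (S)-2-hydroxy-3-(4-hydroxyphenyl)-1-{2-methoxy-4-[(2-methylbut-3-yn-2-yl)oxy]phenyl}propan-1-one | C#CC(C)(C)Oc1ccc(C(=O)[C@@H](O)Cc2ccc(O)cc2)c(OC)c1
F10 | step 9 | free-hydroxyl allenyl dienone, 4-[(S)-2-hydroxy-3-(4-hydroxyphenyl)propanoyl]-3-methoxy-6-(3-methylbuta-1,2-dien-1-yl)cyclohexa-2,4-dien-1-one | O=C1C=C(OC)C(C(=O)[C@@H](O)Cc2ccc(O)cc2)=CC1C=C=C(C)C
F11 | step 9 | (S)-2-hydroxy-1-[4-hydroxy-2-methoxy-5-(3-methylbuta-1,2-dien-1-yl)phenyl]-3-(4-hydroxyphenyl)propan-1-one | Oc1cc(OC)c(C(=O)[C@@H](O)Cc2ccc(O)cc2)cc1C=C=C(C)C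
F12 | step 9 | free-hydroxyl ortho-quinone methide, (Z)-4-[(S)-2-hydroxy-3-(4-hydroxyphenyl)propanoyl]-3-methoxy-6-(3-methylbut-2-en-1-ylidene)cyclohexa-2,4-dien-1-one | O=C1C=C(OC)C(C(=O)[C@@H](O)Cc2ccc(O)cc2)=C/C1=C/C=C(C)C
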